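**Retrosynthetic overview**

1. Target ⇒ Shi epoxidation of the side-chain prenyl alkene (last step) ⇐ cross-metathesis of an allyl group ⇐ angeloylation of a C1,C8-diol with angelic anhydride, the C2 angelate being already in place.
2. Diol ⇒ catalyst-controlled allylboration (C8–C9 bond) of a 2-substituted propenal stored as a lactol; its C7 methylene comes from an amine-catalysed α-methylenation, and the lactol from an ester-sparing borane reduction of a γ-lactone.
3. Lactone C2-angelate ⇒ esterification of the only free hydroxyl of a cis-fused hydroxy γ-lactone ⇐ Baeyer–Villiger oxidation of a ring-fused cyclobutanone (C1–O with retention) after a C2–OH-directed epoxidation.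
4. Cyclobutanone ⇒ enantioselective Brønsted-acid-catalysed endo Diels–Alder reaction of cyclobutenone with a tiglaldehyde-derived 1-siloxy diene; this builds the only carbocycle and sets C1, C2 and C6.
5. Ring order: cyclohexene (carrying the four-membered ring of the dienophile) → ring oxirane → temporary lactone/lactol (opened at C8) → side-chain oxirane.

Locants used in the text: ring carbons C1–C6 (C1, C2 = ester carbons, C3/C4 = epoxide carbons, C6 = carbon bearing the side chain); side chain C7 (bearing the exo-methylene), C8 (ester carbon), C9, C10, C11.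

Assumption: 3-bromocyclobutanone and angelic anhydride are taken as commercially available, and the sense of induction in step 3 must be settled by trial (both enantiomers of the acid are equally accessible).

**Route**

Step 1
Reactants: 1 (2E)-2-methylbut-2-enal (tiglaldehyde)
Product: 2 (1E)-2-methyl-1-[(triisopropylsilyl)oxy]buta-1,3-diene
Conditions: i-Pr3SiOTf (1.1 equiv), Et3N (1.5 equiv), Et2O, 0 °C → rt
Reagents that add atoms: triisopropylsilyl trifluoromethanesulfonate, CC(C)[Si](C(C)C)(C(C)C)OS(=O)(=O)C(F)(F)F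
Why: Silyl dienol ether formation by soft enolisation, in which the silyl triflate activates the enal and Et3N removes a γ-proton of the s-trans conformer, so the 1-siloxy diene forms mainly as the 1E isomer (the minor 1Z isomer is inert in step 3) and no stereocentre is created.

Step 2
Reactants: 3 3-bromocyclobutan-1-one
Product: 4 cyclobut-2-en-1-one
Conditions: n-Bu3N (1.1 equiv), neat, rt, reduced pressure, product condensed at −78 °C and kept as a cold toluene solution
Reagents that add atoms: none
Why: E1cB dehydrobromination of the β-bromo ketone by the tertiary amine gives the strained enone, which is distilled away from the base as it forms and used at once.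

Step 3
Reactants: 2 (1E)-2-methyl-1-[(triisopropylsilyl)oxy]buta-1,3-diene; 4 cyclobut-2-en-1-one
Product: 6 (1R,5S,6S)-5-hydroxy-4-methylbicyclo[4.2.0]oct-3-en-7-one, via silyl ether cycloadduct 5 (not isolated)
Conditions: 3,3'-bis(2,4,6-triisopropylphenyl)-1,1'-binaphthyl-2,2'-diyl N-triflylphosphoramide (5 mol%, enantiomer chosen for the configuration of 6), toluene, −78 °C; then HF·pyridine, THF, 0 °C → rt
Reagents that add atoms: none
Why: Proposed new method: a strongly acidic chiral N-triflylphosphoramide hydrogen-bonds or protonates the carbonyl of cyclobutenone inside its 3,3'-aryl pocket, so that the siloxy diene adds to one enantioface through the endo transition state (carbonyl under the diene, siloxy group outside) with the "ortho" regiochemistry dictated by the 1-siloxy group, which places the C1–C(=O), C6–CH2 and C2–O bonds all cis and fixes C1, C2 and C6 in one event before fluoride removes the silyl group, the closest known reaction types being the chiral N-triflylphosphoramide-catalysed Diels–Alder reaction of ethyl vinyl ketone with siloxy dienes and the uncatalysed or ZnCl2-promoted racemic endo Diels–Alder reactions of cyclobutenone.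

Step 4
Reactants: 6 (1R,5S,6S)-5-hydroxy-4-methylbicyclo[4.2.0]oct-3-en-7-one
Product: 8 (3aR,5R,6S,7S,7aS)-5,6-epoxy-7-hydroxy-6-methylhexahydro-1-benzofuran-2(3H)-one, via epoxy ketone 7 (not isolated)
Conditions: VO(acac)2 (2 mol%), t-BuOOH (1.3 equiv), CH2Cl2, 0 °C → rt; then mCPBA (1.3 equiv), NaHCO3, 0 °C
Reagents that add atoms: tert-butyl hydroperoxide, CC(C)(C)OO; mCPBA (3-chloroperoxybenzoic acid), OOC(=O)c1cccc(Cl)c1
Why: The hydroxyl-directed VO(acac)2/t-BuOOH epoxidation delivers oxygen to C3=C4 from the face of the allylic C2–OH (setting C3 and C4 cis to the three existing substituents), and the Baeyer–Villiger oxidation of the strained cyclobutanone then inserts oxygen on the more substituted ring-fusion side with retention, turning the C1–C(=O) bond into the cis C1–O bond.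

Step 5
Reactants: 8 (3aR,5R,6S,7S,7aS)-5,6-epoxy-7-hydroxy-6-methylhexahydro-1-benzofuran-2(3H)-one; 9 angelic acid [(2Z)-2-methylbut-2-enoic acid]
Product: 11 (3aR,5R,6R,7S,7aS)-5,6-epoxy-6-methyl-2-oxooctahydro-1-benzofuran-7-yl (2Z)-2-methylbut-2-enoate, via angelic 2,4,6-trichlorobenzoic anhydride 10 (not isolated)
Conditions: 9 (3 equiv), 2,4,6-Cl3C6H2COCl (3 equiv), Et3N (6 equiv), toluene, rt, 2 h, filtered; then 8, 80 °C
Reagents that add atoms: none
Why: Yamaguchi-type esterification of the hindered C2–OH while it is the only hydroxyl in the molecule, in which the mixed anhydride acylates at its less hindered angeloyl carbonyl, the absence of a nucleophilic catalyst suppresses Z-to-E isomerisation, the alkoxide-free conditions avoid translactonisation, and C2 keeps its configuration because no C–O bond is broken (the descriptor of the epoxide carbon C3 changes from S to R only through the CIP ranking).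

Step 6
Reactants: 11 (3aR,5R,6R,7S,7aS)-5,6-epoxy-6-methyl-2-oxooctahydro-1-benzofuran-7-yl (2Z)-2-methylbut-2-enoate
Product: 12 (3aR,5R,6R,7S,7aS)-5,6-epoxy-2-hydroxy-6-methyloctahydro-1-benzofuran-7-yl (2Z)-2-methylbut-2-enoate (lactol, both anomers)
Conditions: disiamylborane (Me2CHCHMe)2BH (3 equiv, fresh 0.5 M solution in THF), THF, 0 °C → rt; then H2O, rt
Reagents that add atoms: none
Why: Chemoselective lactone-to-lactol reduction with a hindered dialkylborane, which adds once to the γ-lactone carbonyl to give an O-boryl lactol (hydrolysed on work-up) but does not reduce carboxylic esters, hydroborate the trisubstituted electron-poor angelate alkene or open the epoxide, as known from the reduction of acylated aldonolactones to acylated lactols, so no stereocentre is touched.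

Step 7
Reactants: 12 (3aR,5R,6R,7S,7aS)-5,6-epoxy-2-hydroxy-6-methyloctahydro-1-benzofuran-7-yl (2Z)-2-methylbut-2-enoate; 13 formaldehyde
Product: 14 (3aR,5R,6R,7S,7aS)-5,6-epoxy-2-hydroxy-6-methyl-3-methylideneoctahydro-1-benzofuran-7-yl (2Z)-2-methylbut-2-enoate (lactol, in equilibrium with the open 2-substituted propenal)
Conditions: 37% aq. CH2O, pyrrolidine (10 mol%), EtCO2H (10 mol%), i-PrOH, 45 °C
Reagents that add atoms: none
Why: Amine-catalysed Mannich-type α-methylenation of an aldehyde, in which the ring-opened hydroxy aldehyde tautomer forms an enamine at C7, adds to the formaldehyde-derived iminium ion and loses the amine to give the 2-substituted propenal, which closes again to the lactol without creating a stereocentre and without touching the β,β-disubstituted angelate.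

Step 8
Reactants: 14 (3aR,5R,6R,7S,7aS)-5,6-epoxy-2-hydroxy-6-methyl-3-methylideneoctahydro-1-benzofuran-7-yl (2Z)-2-methylbut-2-enoate; 15 allylboronic acid pinacol ester
Product: 16 (1R,2S,3S,4R,6R)-3-hydroxy-4-[(3S)-3-hydroxyhexa-1,5-dien-2-yl]-1-methyl-7-oxabicyclo[4.1.0]heptan-2-yl (2Z)-2-methylbut-2-enoate
Conditions: (S)-TRIP [(S)-3,3'-bis(2,4,6-triisopropylphenyl)-1,1'-binaphthyl-2,2'-diyl hydrogen phosphate] (10 mol%), toluene, −30 → 0 °C
Reagents that add atoms: none
Why: Chiral phosphoric acid-catalysed allylboration of the ring-opened enal tautomer, in which the acid activates the boronate in a chair six-membered transition state and the (S)-acid directs allyl transfer to the Si face, so C8 is set as S by catalyst control as established for aryl and α,β-unsaturated aldehydes, and the C1–OH is released at the same time.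

Step 9
Reactants: 16 (1R,2S,3S,4R,6R)-3-hydroxy-4-[(3S)-3-hydroxyhexa-1,5-dien-2-yl]-1-methyl-7-oxabicyclo[4.1.0]heptan-2-yl (2Z)-2-methylbut-2-enoate; 17 angelic anhydride [(2Z)-2-methylbut-2-enoic anhydride]
Product: 18 (1R,2S,3S,4R,6R)-4-[(3S)-3-{[(2Z)-2-methylbut-2-enoyl]oxy}hexa-1,5-dien-2-yl]-1-methyl-7-oxabicyclo[4.1.0]heptane-2,3-diyl bis[(2Z)-2-methylbut-2-enoate]
Conditions: LiN(SiMe3)2 (2.1 equiv), THF, −78 °C; then 17 (3 equiv), −78 → 0 °C; aq. NH4Cl
Reagents that add atoms: none
Why: Stereoconservative alkoxide acylation with the symmetric anhydride, in which the lithium alkoxides of C1–OH and C8–OH are angeloylated at low temperature without a nucleophilic catalyst (so the Z geometry is kept), C1 and C8 retain configuration because no C–O bond is broken, and any 1,2-acyl shift between C2 and C1 is inconsequential because both oxygens end as angelates.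

Step 10
Reactants: 18 tris-angelate with the allyl side chain (name as in step 9); 19 2-methylbut-2-ene
Product: 20 (1R,2S,3S,4R,6R)-1-methyl-4-[(3S)-6-methyl-3-{[(2Z)-2-methylbut-2-enoyl]oxy}hepta-1,5-dien-2-yl]-7-oxabicyclo[4.1.0]heptane-2,3-diyl bis[(2Z)-2-methylbut-2-enoate]
Conditions: second-generation Grubbs catalyst RuCl2(=CHPh)(H2IMes)(PCy3) (5 mol%), 2-methylbut-2-ene (excess), CH2Cl2, 40 °C
Reagents that add atoms: none
Why: Olefin cross-metathesis, in which only the monosubstituted terminal alkene engages the ruthenium alkylidene and exchange with excess 2-methylbut-2-ene gives the prenyl olefin, while the 1,1-disubstituted C7 methylene and the trisubstituted, electron-poor angelate alkenes are inert.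

Step 11
Reactants: 20 prenyl triester (name as in step 10)
Product: 21 (1R,2S,3S,4R,6R)-4-{(3S)-4-[(2R)-3,3-dimethyloxiran-2-yl]-3-{[(2Z)-2-methylbut-2-enoyl]oxy}but-1-en-2-yl}-1-methyl-7-oxabicyclo[4.1.0]heptane-2,3-diyl bis[(2Z)-2-methylbut-2-enoate] (CNP0258231.4)
Conditions: Shi ketone derived from D-fructose (30 mol%), KHSO5 (as 2KHSO5·KHSO4·K2SO4), K2CO3, Bu4NHSO4, aq. Na2B4O7 buffer (pH 10.5), MeCN/CH2(OMe)2, 0 °C
Reagents that add atoms: potassium peroxymonosulfate KHSO5, [K+].[O-]S(=O)(=O)OO
Why: Shi asymmetric epoxidation, in which the chiral dioxirane formed from the fructose-derived ketone epoxidises the only electron-rich trisubstituted alkene through a spiro transition state to give the 10R epoxide by catalyst control, while the conjugated angelate alkenes and the ester-deactivated 1,1-disubstituted alkene react far more slowly.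

**Compound list**

1 | (2E)-2-methylbut-2-enal (tiglaldehyde) | C/C=C(\C)C=O | starting material
2 | (1E)-2-methyl-1-[(triisopropylsilyl)oxy]buta-1,3-diene | C=C/C(C)=C/O[Si](C(C)C)(C(C)C)C(C)C | intermediate
3 | 3-bromocyclobutan-1-one | O=C1CC(Br)C1 | starting material
4 | cyclobut-2-en-1-one | O=C1C=CC1 | intermediate
5 | (1R,5S,6S)-4-methyl-5-[(triisopropylsilyl)oxy]bicyclo[4.2.0]oct-3-en-7-one (cis-fused, silyloxy cis to the carbonyl-bearing fusion bond) | O=C1C[C@H]2CC=C(C)[C@@H](O[Si](C(C)C)(C(C)C)C(C)C)[C@@H]12 | intermediate (not isolated)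
6 | (1R,5S,6S)-5-hydroxy-4-methylbicyclo[4.2.0]oct-3-en-7-one | O=C1C[C@H]2CC=C(C)[C@@H](O)[C@@H]12 | intermediate
7 | (1R,3R,4S,5S,6S)-3,4-epoxy-5-hydroxy-4-methylbicyclo[4.2.0]octan-7-one (epoxide cis to OH) | O=C1C[C@H]2C[C@H]3O[C@@]3(C)[C@@H](O)[C@@H]12 | intermediate (not isolated)
8 | (3aR,5R,6S,7S,7aS)-5,6-epoxy-7-hydroxy-6-methylhexahydro-1-benzofuran-2(3H)-one | O=C1C[C@H]2C[C@H]3O[C@@]3(C)[C@@H](O)[C@H]2O1 | intermediate
9 | angelic acid, (2Z)-2-methylbut-2-enoic acid | C/C=C(/C)C(=O)O | starting material
10 | angelic 2,4,6-trichlorobenzoic anhydride | C/C=C(/C)C(=O)OC(=O)c1c(Cl)cc(Cl)cc1Cl | intermediate (not isolated)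
11 | (3aR,5R,6R,7S,7aS)-5,6-epoxy-6-methyl-2-oxooctahydro-1-benzofuran-7-yl (2Z)-2-methylbut-2-enoate | O=C1C[C@H]2C[C@H]3O[C@@]3(C)[C@@H](OC(=O)/C(C)=C\C)[C@H]2O1 | intermediate
12 | (3aR,5R,6R,7S,7aS)-5,6-epoxy-2-hydroxy-6-methyloctahydro-1-benzofuran-7-yl (2Z)-2-methylbut-2-enoate (both anomers) | OC1C[C@H]2C[C@H]3O[C@@]3(C)[C@@H](OC(=O)/C(C)=C\C)[C@H]2O1 | intermediate
13 | formaldehyde | C=O | starting material
14 | (3aR,5R,6R,7S,7aS)-5,6-epoxy-2-hydroxy-6-methyl-3-methylideneoctahydro-1-benzofuran-7-yl (2Z)-2-methylbut-2-enoate (both anomers) | OC1C(=C)[C@H]2C[C@H]3O[C@@]3(C)[C@@H](OC(=O)/C(C)=C\C)[C@H]2O1 | intermediate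
15 | allylboronic acid pinacol ester | C=CCB1OC(C)(C)C(C)(C)O1 | starting material
16 | (1R,2S,3S,4R,6R)-3-hydroxy-4-[(3S)-3-hydroxyhexa-1,5-dien-2-yl]-1-methyl-7-oxabicyclo[4.1.0]heptan-2-yl (2Z)-2-methylbut-2-enoate | C=C([C@H](CC=C)O)[C@H]1C[C@H]2O[C@@]2(C)[C@@H](OC(=O)/C(C)=C\C)[C@H]1O | intermediate
17 | angelic anhydride, (2Z)-2-methylbut-2-enoic anhydride | C/C=C(/C)C(=O)OC(=O)/C(C)=C\C | starting material
18 | (1R,2S,3S,4R,6R)-4-[(3S)-3-{[(2Z)-2-methylbut-2-enoyl]oxy}hexa-1,5-dien-2-yl]-1-methyl-7-oxabicyclo[4.1.0]heptane-2,3-diyl bis[(2Z)-2-methylbut-2-enoate] | C=C([C@H](CC=C)OC(=O)/C(C)=C\C)[C@H]1C[C@H]2O[C@@]2(C)[C@@H](OC(=O)/C(C)=C\C)[C@H]1OC(=O)/C(C)=C\C | intermediate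
19 | 2-methylbut-2-ene | CC=C(C)C | starting material
20 | (1R,2S,3S,4R,6R)-1-methyl-4-[(3S)-6-methyl-3-{[(2Z)-2-methylbut-2-enoyl]oxy}hepta-1,5-dien-2-yl]-7-oxabicyclo[4.1.0]heptane-2,3-diyl bis[(2Z)-2-methylbut-2-enoate] | C=C([C@H](CC=C(C)C)OC(=O)/C(C)=C\C)[C@H]1C[C@H]2O[C@@]2(C)[C@@H](OC(=O)/C(C)=C\C)[C@H]1OC(=O)/C(C)=C\C | intermediate
21 | (1R,2S,3S,4R,6R)-4-{(3S)-4-[(2R)-3,3-dimethyloxiran-2-yl]-3-{[(2Z)-2-methylbut-2-enoyl]oxy}but-1-en-2-yl}-1-methyl-7-oxabicyclo[4.1.0]heptane-2,3-diyl bis[(2Z)-2-methylbut-2-enoate] | C=C([C@H](C[C@H]1OC1(C)C)OC(=O)/C(C)=C\C)[C@H]1C[C@H]2O[C@@]2(C)[C@@H](OC(=O)/C(C)=C\C)[C@H]1OC(=O)/C(C)=C\C | target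

**Step count**

Total steps: 11. Longest linear sequence: 10 (steps 1 and 3–11; step 2 is a one-step side branch).

**Three steps most likely to fail**

Step 3 (the proposed new method). The siloxy diene may be protonated or desilylated by the strong acid, and the enantioselectivity is untested. The fallback sets out from 2 and 4 and comes back at 6. The uncatalysed cycloaddition of 2 and 4 (toluene, 25–40 °C, the known thermal endo mode of cyclobutenone) gives the racemic silyl ether, that is 5 together with its mirror image, the ent-silyl ether F1. The same HF·pyridine treatment gives racemic alcohol, 6 plus the ent-alcohol F2. An isothiourea-catalysed acylative kinetic resolution of this secondary allylic alcohol (benzotetramisole antipode chosen so that F2 is acylated faster, (i-PrCO)2O, i-Pr2NEt, CHCl3, 0 °C) converts F2 into the isobutyrate F3. F3 is removed by chromatography, and enantioenriched 6 (at most 50%) re-enters at step 4.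

Step 8. The aldehyde is available only through the lactol–enal equilibrium, and the free hydroxyl, the angelate and the epoxide meet an acid catalyst. The fallback sets out from 14 and comes back at 16. Reduction of 14 with NaBH4/CeCl3·7H2O (MeOH, −20 °C) traps the open enal as the primary allylic alcohol, the allylic diol angelate F4. A transfer-hydrogenative carbonyl allylation from the alcohol oxidation level then forms the C8–C9 bond: [Ir(cod)Cl]2, SEGPHOS (antipode selected for 8S), 4-chloro-3-nitrobenzoic acid, Cs2CO3, allyl acetate, THF, 100 °C. This reaction is selective for primary over secondary alcohols, sets C8 under catalyst control without a free aldehyde or lactol, and gives 16.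

Step 9. Two hydroxyls, one of them flanked by an ester and the bulky side chain, must be acylated with an acyl group that isomerises easily to the tiglate. The fallback sets out from 16 and comes back at 18. The diol 16 is esterified with 2-[bis(2,2,2-trifluoroethoxy)phosphoryl]propanoic acid (EDC·HCl, DMAP, CH2Cl2) to the bis-phosphonopropanoate F5. A twofold Z-selective Horner–Wadsworth–Emmons olefination of the Still–Gennari type (KN(SiMe3)2, 18-crown-6, acetaldehyde, THF, −78 °C) then builds the two missing angelate double bonds on the molecule and gives 18.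

**Further compounds**

F1 | step 3 | (1S,5R,6R)-4-methyl-5-[(triisopropylsilyl)oxy]bicyclo[4.2.0]oct-3-en-7-one (enantiomer of 5) | O=C1C[C@@H]2CC=C(C)[C@H](O[Si](C(C)C)(C(C)C)C(C)C)[C@H]12
F2 | step 3 | (1S,5R,6R)-5-hydroxy-4-methylbicyclo[4.2.0]oct-3-en-7-one (enantiomer of 6) | O=C1C[C@@H]2CC=C(C)[C@H](O)[C@H]12
F3 | step 3 | (1S,5R,6R)-4-methyl-7-oxobicyclo[4.2.0]oct-3-en-5-yl 2-methylpropanoate (locants as in 6) | O=C1C[C@@H]2CC=C(C)[C@H](OC(=O)C(C)C)[C@H]12
F4 | step 8 | (1R,2S,3S,4R,6R)-3-hydroxy-4-(3-hydroxyprop-1-en-2-yl)-1-methyl-7-oxabicyclo[4.1.0]heptan-2-yl (2Z)-2-methylbut-2-enoate | OCC(=C)[C@H]1C[C@H]2O[C@@]2(C)[C@@H](OC(=O)/C(C)=C\C)[C@H]1O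
F5 | step 9 | bis{2-[bis(2,2,2-trifluoroethoxy)phosphoryl]propanoate} of diol 16 at C1–O and C8–O (phosphonate α-carbons unspecified) | C=C([C@H](CC=C)OC(=O)C(C)P(=O)(OCC(F)(F)F)OCC(F)(F)F)[C@H]1C[C@H]2O[C@@]2(C)[C@@H](OC(=O)/C(C)=C\C)[C@H]1OC(=O)C(C)P(=O)(OCC(F)(F)F)OCC(F)(F)F
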